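The heptane chain is cut between C2 and the acetoxy-bearing carbon C3. The feature exploited is the C3–O–acetyl unit: it is the adduct of an aldehyde and acetyl bromide. The (R)-3-benzyloxy aldehyde carrying C3–C7 and the 4-benzyloxyphenyl ring is turned into a 1-bromoalkyl acetate (both epimers), which a chiral nickel catalyst couples with the 2-arylethylzinc reagent carrying C1–C2 and the protected catechol ring. This one stereoconvergent operation forms C2–C3, sets C3 as R under catalyst control and places the acetyl group on O3 alone, so O3 and O5 never have to be differentiated. C5 comes from an enantioselective allylation; hydrogenolysis of four benzyl ethers ends the route.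

Key step: step 8

Remark on the chemistry (assumption): the target is the (3R,5R) anti isomer. The facial sense of the chiral catalysts in steps 2 and 8 is assigned by analogy with closely related substrates. The ligand enantiomer used is the one that gives the R carbinol carbon; this would be confirmed on 4 by Mosher ester analysis and on 13 by acetonide 13C analysis of a derived 1,3-diol sample.

**Step 1**
Reactants: 1 3-(4-hydroxyphenyl)propan-1-ol
Product: 2 3-[4-(benzyloxy)phenyl]propan-1-ol
Conditions: BnBr (1.05 equiv), K2CO3, acetone, reflux
Reagents that add atoms: benzyl bromide, BrCc1ccccc1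
Why: Williamson ether synthesis in which carbonate deprotonates only the phenol, so the primary alcohol should stay free.

**Step 2**
Reactants: 2 3-[4-(benzyloxy)phenyl]propan-1-ol
Product: 4 (3R)-1-[4-(benzyloxy)phenyl]hex-5-en-3-ol, via 3-[4-(benzyloxy)phenyl]propanal 3 (not isolated)
Conditions: [Ir(cod)Cl]2 (2.5 mol %), (S)-Cl,MeO-BIPHEP (5 mol %), 4-chloro-3-nitrobenzoic acid (10 mol %), Cs2CO3 (20 mol %), allyl acetate (2 equiv), THF, 100 °C, sealed tube
Reagents that add atoms: allyl acetate, C=CCOC(C)=O
Why: Krische transfer-hydrogenative carbonyl allylation, in which the cyclometalated chiral iridium π-allyl complex dehydrogenates 2 to aldehyde 3 and delivers allyl to one enantiotopic face through a closed chair transition state, so the ligand should set the C–OH centre as R.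

**Step 3**
Reactants: 4 (3R)-1-[4-(benzyloxy)phenyl]hex-5-en-3-ol
Product: 5 1-(benzyloxy)-4-[(3R)-3-(benzyloxy)hex-5-en-1-yl]benzene
Conditions: NaH, BnBr, Bu4NI (cat.), THF/DMF, 0 °C to rt
Reagents that add atoms: benzyl bromide, BrCc1ccccc1
Why: Williamson etherification of the secondary alkoxide, which does not touch the carbinol C–O bond, so the R configuration should be retained.

**Step 4**
Reactants: 5 1-(benzyloxy)-4-[(3R)-3-(benzyloxy)hex-5-en-1-yl]benzene
Product: 7 (3R)-3-(benzyloxy)-5-[4-(benzyloxy)phenyl]pentanal, via secondary ozonide 6 (not isolated)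
Conditions: O3, CH2Cl2, −78 °C (Sudan Red 7B end-point); then PPh3, −78 °C to rt
Reagents that add atoms: ozone, [O-][O+]=O
Why: Criegee ozonolysis with reductive work-up, in which the terminal alkene reacts much faster than the alkoxyarenes and the indicator should prevent over-ozonation; the stereocentre is not involved.

**Step 5**
Reactants: 8 2-(3,4-dihydroxyphenyl)ethanol (hydroxytyrosol)
Product: 9 2-[3,4-bis(benzyloxy)phenyl]ethanol
Conditions: BnBr (2.1 equiv), K2CO3, acetone, N2, reflux
Reagents that add atoms: benzyl bromide, BrCc1ccccc1
Why: Williamson ether synthesis selective for the two phenolic hydroxyls over the primary alcohol, run under nitrogen to avoid catechol oxidation.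

**Step 6**
Reactants: 9 2-[3,4-bis(benzyloxy)phenyl]ethanol
Product: 10 1,2-bis(benzyloxy)-4-(2-iodoethyl)benzene
Conditions: I2, PPh3, imidazole, CH2Cl2, 0 °C to rt
Reagents that add atoms: iodine, II
Why: Appel-type (Garegg–Samuelsson) iodination, in which the primary alkoxyphosphonium ion is displaced by iodide in an SN2 step.

**Step 7**
Reactants: 10 1,2-bis(benzyloxy)-4-(2-iodoethyl)benzene
Product: 11 {2-[3,4-bis(benzyloxy)phenyl]ethyl}zinc iodide (titrated solution, used directly)
Conditions: Zn dust (activated with cat. I2), DMA, rt to 40 °C; titration with I2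
Reagents that add atoms: zinc, [Zn]
Why: direct oxidative insertion of activated zinc into the primary C–I bond, which should tolerate the aryl benzyl ethers and give a 2-arylethylzinc halide that is stable in solution.

**Step 8**
Reactants: 7 (3R)-3-(benzyloxy)-5-[4-(benzyloxy)phenyl]pentanal; 11 {2-[3,4-bis(benzyloxy)phenyl]ethyl}zinc iodide
Product: 13 (3R,5R)-5-(benzyloxy)-7-[4-(benzyloxy)phenyl]-1-[3,4-bis(benzyloxy)phenyl]heptan-3-yl acetate, via 1-bromoalkyl acetate 12 (not isolated)
Conditions: (i) AcBr (1.0 equiv), ZnBr2 (2 mol %), CH2Cl2, −20 to 0 °C, then evaporation; (ii) 11 (1.3 equiv), NiBr2·glyme (10 mol %), chiral bis(oxazoline) ligand L* (12 mol %), THF/DMA, 0 °C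
Reagents that add atoms: acetyl bromide, CC(=O)Br
Why: Acetyl bromide adds across the C=O of 7 to give the 1-bromoalkyl acetate 12 as both epimers at the bromine-bearing carbon (the future C3); Ni(I) abstracts bromine from either epimer to give the same planar α-acetoxyalkyl radical, which is captured by the chiral L*Ni(II)–CH2CH2Ar species formed by transmetalation from 11, and reductive elimination from Ni(III) forms the C2–C3 bond. The closest known reaction type is the nickel-catalysed enantioconvergent Negishi-type alkyl–alkyl coupling of racemic 1-bromoalkyl esters, made from an aldehyde and an acyl bromide, with alkylzinc halides. No ring is closed. The new stereocentre C3 should be set as R by the chiral ligand at the radical-capture and reductive-elimination stage; the C5 benzyloxy centre is 1,3-remote and should exert little bias, so both epimers of 12 should converge on the 3R,5R anti product. The step needs chemoselective addition of acetyl bromide to the aldehyde in the presence of four benzyl ethers, secured by one equivalent of AcBr at low temperature and the much higher reactivity of the aldehyde, and coupling without chain-walking of the arylethyl–nickel to the benzylic position, secured by fast reductive elimination at 0 °C on the N,N-ligated nickel. Because the acetyl group arrives as part of the electrophile and O5 is a benzyl ether, the acetate can only sit on O3.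

**Step 9**
Reactants: 13 (3R,5R)-5-(benzyloxy)-7-[4-(benzyloxy)phenyl]-1-[3,4-bis(benzyloxy)phenyl]heptan-3-yl acetate
Product: 14 (3R,5R)-1-(3,4-dihydroxyphenyl)-5-hydroxy-7-(4-hydroxyphenyl)heptan-3-yl acetate
Conditions: H2 (1 atm), 10% Pd/C, EtOAc/THF, rt; filtration under Ar
Reagents that add atoms: none
Why: heterogeneous catalytic hydrogenolysis should cleave the three aryl benzyl ethers and the secondary alkyl benzyl ether under neutral conditions, where the acetate is inert and 1,3-acetyl migration is not triggered; no stereocentre is touched.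

**Compound list**

1 | 3-(4-hydroxyphenyl)propan-1-ol | OCCCc1ccc(O)cc1 | starting material
2 | 3-[4-(benzyloxy)phenyl]propan-1-ol | OCCCc1ccc(OCc2ccccc2)cc1 | intermediate
3 | 3-[4-(benzyloxy)phenyl]propanal (not isolated) | O=CCCc1ccc(OCc2ccccc2)cc1 | intermediate
4 | (3R)-1-[4-(benzyloxy)phenyl]hex-5-en-3-ol | C=CC[C@H](O)CCc1ccc(OCc2ccccc2)cc1 | intermediate
5 | 1-(benzyloxy)-4-[(3R)-3-(benzyloxy)hex-5-en-1-yl]benzene | C=CC[C@H](OCc1ccccc1)CCc1ccc(OCc2ccccc2)cc1 | intermediate
6 | 3-{(2R)-2-(benzyloxy)-4-[4-(benzyloxy)phenyl]butyl}-1,2,4-trioxolane, secondary ozonide, mixture at the ring carbon (not isolated) | C1OC(C[C@H](OCc2ccccc2)CCc2ccc(OCc3ccccc3)cc2)OO1 | intermediate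
7 | (3R)-3-(benzyloxy)-5-[4-(benzyloxy)phenyl]pentanal | O=CC[C@H](OCc1ccccc1)CCc1ccc(OCc2ccccc2)cc1 | intermediate
8 | 2-(3,4-dihydroxyphenyl)ethanol (hydroxytyrosol) | OCCc1ccc(O)c(O)c1 | starting material
9 | 2-[3,4-bis(benzyloxy)phenyl]ethanol | OCCc1ccc(OCc2ccccc2)c(OCc2ccccc2)c1 | intermediate
10 | 1,2-bis(benzyloxy)-4-(2-iodoethyl)benzene | ICCc1ccc(OCc2ccccc2)c(OCc2ccccc2)c1 | intermediate
11 | {2-[3,4-bis(benzyloxy)phenyl]ethyl}zinc iodide (solution) | I[Zn]CCc1ccc(OCc2ccccc2)c(OCc2ccccc2)c1 | intermediate
12 | (3R)-3-(benzyloxy)-5-[4-(benzyloxy)phenyl]-1-bromopentyl acetate, both C1 epimers (not isolated) | CC(=O)OC(Br)C[C@H](OCc1ccccc1)CCc1ccc(OCc2ccccc2)cc1 | intermediate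
13 | (3R,5R)-5-(benzyloxy)-7-[4-(benzyloxy)phenyl]-1-[3,4-bis(benzyloxy)phenyl]heptan-3-yl acetate | CC(=O)O[C@H](CCc1ccc(OCc2ccccc2)c(OCc2ccccc2)c1)C[C@H](OCc1ccccc1)CCc1ccc(OCc2ccccc2)cc1 | intermediate
14 | (3R,5R)-1-(3,4-dihydroxyphenyl)-5-hydroxy-7-(4-hydroxyphenyl)heptan-3-yl acetate | CC(=O)O[C@H](CCc1ccc(O)c(O)c1)C[C@H](O)CCc1ccc(O)cc1 | target

Total step count: 9.
Longest linear sequence: 6 steps (1, 2, 3, 4, 8, 9); steps 5–7 form the convergent branch.

**Steps most likely to fail**

Step 8. The risks are insufficient catalyst control over the configuration at C3 next to the existing C5 centre, cleavage of a benzyl ether by acetyl bromide during formation of the bromo acetate, and isomerisation of the arylethyl–nickel species before C–C bond formation. The fallback sets out from iodide 10 and aldehyde 7 and forms the same C2–C3 bond by a catalytic asymmetric organozinc addition. Iodine–zinc exchange of 10 with Et2Zn (CuI cat., 50 °C, volatiles removed) should give bis{2-[3,4-bis(benzyloxy)phenyl]ethyl}zinc F1. Addition of F1 to 7 with Ti(OiPr)4 and catalytic (1S,2S)-1,2-bis(trifluoromethanesulfonamido)cyclohexane (toluene, −20 °C; the ligand enantiomer expected to direct Re-face attack) should give (3R,5R)-5-(benzyloxy)-7-[4-(benzyloxy)phenyl]-1-[3,4-bis(benzyloxy)phenyl]heptan-3-ol F2 under reagent control. Acetylation (Ac2O, pyridine, DMAP, CH2Cl2) rejoins the route at 13.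

Step 9. The risks are slow cleavage of the secondary alkyl benzyl ether with long contact times, 1,3-migration of the acetyl group from O3 to the freed O5, and oxidation of the catechol during work-up. The fallback sets out from 13 and replaces hydrogenolysis by Lewis-acid debenzylation with a cation scavenger: BCl3 and pentamethylbenzene in CH2Cl2 at −78 °C, quenched cold with CHCl3/MeOH. It should remove all four benzyl groups while leaving the ester in place and comes back to the route directly at 14. It makes no compound outside the list (F0).

Step 2. The risks are incomplete conversion or insufficient enantiofacial discrimination in the transfer-hydrogenative allylation of an unbranched aliphatic alcohol. The fallback sets out from 2: oxidation with Dess–Martin periodinane (CH2Cl2, rt) gives aldehyde 3, isolated in this case. Keck allylation (allyltributylstannane, (S)-BINOL/Ti(OiPr)4 cat., 4 Å MS, CH2Cl2, −20 °C; the BINOL enantiomer expected to give the R carbinol) then rejoins the route at 4. It makes no compound outside the list (F0).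

**Further compounds**

F1 | step 8 | bis{2-[3,4-bis(benzyloxy)phenyl]ethyl}zinc | [Zn](CCc1ccc(OCc2ccccc2)c(OCc2ccccc2)c1)CCc1ccc(OCc2ccccc2)c(OCc2ccccc2)c1
F2 | step 8 | (3R,5R)-5-(benzyloxy)-7-[4-(benzyloxy)phenyl]-1-[3,4-bis(benzyloxy)phenyl]heptan-3-ol | O[C@H](CCc1ccc(OCc2ccccc2)c(OCc2ccccc2)c1)C[C@H](OCc1ccccc1)CCc1ccc(OCc2ccccc2)cc1
F0 | step 9 | none | none
F0 | step 2 | none | none
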